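Numbering: C1 ketone, C2=C3 alkene, cyclobutane C4–C5–C11–C10, quaternary C6, carbinol C7, methyls C12 (on C3), C13 (on C10), C14 and C15 (on C6). All fifteen carbons lie on one intact isoprenoid chain joined head to tail (C5–C4–C3–C2–C1–C11–C10–C9–C8–C7–C6 plus four methyls); beyond it the tricycle has just three bonds, C5–C6, C5–C11 and C4–C10, one each for the seven-, six- and four-membered rings. A single enzymatic cationic tricyclisation of acyclic (2E,6E)-farnesyl diphosphate, made from farnesol in two steps, forges these bonds and sets C4, C5, C10 and C11 together. Allylic oxidation (C1), enzymatic hydroxylation (C7), hydroxyl-directed silylation with Tamao oxidation (C14) and angeloylation complete the target.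

Key step: step 3

Remarks on the chemistry (assumptions):
- The same atom labels are used for the carbons of 1–3 that become these ring atoms (C5 is the CH2–O carbon, C6 the terminal alkene carbon bearing C14 and C15); all stereodescriptors refer to this numbering.
- Compound 3 is handled as its trisammonium salt but drawn as the free acid.
- A recombinant α-longipinene synthase that gives the enantiomer drawn for 4 with useful product fidelity is assumed to be available. This enantiomer is (1R,2S,7R,8R) in von Baeyer numbering, the configuration commonly assigned to (+)-α-longipinene. Sesquiterpene co-products would be removed on AgNO3-impregnated silica.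
- The precursor is kept as the native substrate because C7 becomes a cationic centre during the cascade and cannot carry its oxygen through the cyclisation; all oxygens are therefore added afterwards.

Step 1
Reactants: 1 (2E,6E)-farnesol
Product: 2 (2E,6E)-farnesyl chloride
Conditions: NCS, Me2S, CH2Cl2, −40 → 0 °C
Reagents that add atoms: N-chlorosuccinimide, O=C1CCC(=O)N1Cl
Why: Corey–Kim-type chlorination, in which the alkoxysulfonium salt of the primary allylic alcohol is displaced by chloride in an SN2 reaction at the CH2 carbon, so that neither allylic transposition nor E/Z scrambling of the trisubstituted alkenes should occur and no stereocentre is formed.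

Step 2
Reactants: 2 (2E,6E)-farnesyl chloride
Product: 3 (2E,6E)-farnesyl diphosphate (trisammonium salt)
Conditions: (Bu4N)3HP2O7, MeCN, rt; Dowex 50W-X8 (NH4+ form), aq. NH4HCO3/iPrOH; cellulose chromatography, lyophilisation
Reagents that add atoms: tris(tetrabutylammonium) hydrogen diphosphate, CCCC[N+](CCCC)(CCCC)CCCC.CCCC[N+](CCCC)(CCCC)CCCC.CCCC[N+](CCCC)(CCCC)CCCC.OP([O-])(=O)OP([O-])([O-])=O
Why: SN2 displacement of the primary allylic chloride by the diphosphate trianion (direct diphosphorylation of an allylic halide), followed by cation exchange to the water-soluble ammonium form that terpene synthases accept, with both alkene geometries untouched.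

Step 3
Reactants: 3 (2E,6E)-farnesyl diphosphate
Product: 4 (+)-α-longipinene
Conditions: recombinant α-longipinene synthase, MgCl2 (10 mM), HEPES buffer pH 7.5, dithiothreitol, 10% glycerol, 30 °C, pentane overlay
Reagents that add atoms: none
Why: The Mg2+-bound diphosphate ionises and re-adds at the tertiary carbon C3 (nerolidyl diphosphate), and rotation about C3–C4 then gives on re-ionisation the cisoid allyl cation that a cyclohexene containing C3=C4 requires, which is why the (2E) substrate can be used. The closest known reaction type is the terpene-synthase cation–olefin polycyclisation of farnesyl diphosphate, of which α-longipinene formation is a known case. Ring closures: the allyl terminus C5 adds to C6 of the C6=C7 alkene (C5–C6, anti-Markovnikov macrocyclisation to an eleven-membered ring that is later cut down to the seven-membered ring), a 1,3-hydride shift from C5 to C7 restores the C3–C4–C5 allyl cation, C11 of the C10=C11 alkene adds to C5 (C5–C11, cyclohexene, charge at tertiary C10), C4 of the C3=C4 alkene adds to C10 (C4–C10, cyclobutane closed as in the pinyl cation), and deprotonation at C2 then gives the C2=C3 alkene. Stereocentres: C5 and C11 are set by the faces of the allyl cation and of the C10=C11 alkene that the folded chain presents to each other in the active site, and C4 and C10 then follow because the cyclobutane can only close with the seven-membered bridge and the C1–C3 bridge on opposite faces. The step needs complete enantiofacial control and the four-membered exit (C4–C10) instead of the C3–C10 exit to longifolene or early deprotonation; the substrate contributes only the (6E) geometry and the 1,5-spacing of its three alkenes, and the remainder is secured by the water-free, contoured pocket, which deprotonates the C3 cation as soon as the strained ring has formed.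

Step 4
Reactants: 4 (+)-α-longipinene
Product: 5 longipin-2-en-1-one
Conditions: CrO3, 3,5-dimethylpyrazole, CH2Cl2, −20 °C
Reagents that add atoms: chromium trioxide, O=[Cr](=O)=O
Why: Allylic C–H oxidation with the CrO3–3,5-dimethylpyrazole complex converts the only ring allylic methylene, C1, into the conjugated ketone as in the α-pinene-to-verbenone case, since the C12 methyl is a poorer primary donor and the allylic bridgehead C4 cannot become a carbonyl, while the buffered non-acidic medium avoids Wagner–Meerwein opening of the cyclobutane and no stereocentre changes.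

Step 5
Reactants: 5 longipin-2-en-1-one
Product: 6 (7S)-7-hydroxylongipin-2-en-1-one
Conditions: engineered cytochrome P450 BM3 (CYP102A1) variant, NADP+ (cat.), D-glucose, glucose dehydrogenase, air, potassium phosphate buffer pH 8.0, 2% DMSO, 25 °C
Reagents that add atoms: dioxygen, O=O
Why: Cytochrome P450 monooxygenation (hydrogen abstraction by the haem iron–oxo species and oxygen rebound with retention) of an unactivated ring methylene, a reaction type established for terpenoid ketones and lactones including methylenes next to gem-dimethyl carbons; the variant is picked by screening so that the C1 carbonyl anchors the substrate with C7 over the haem, the enone has already removed the competing allylic C–H bonds, and the new C7 stereocentre (S, hydroxyl on the face turned toward C11, cis to C15 and trans to C14) is set by the enzyme pocket.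

Step 6
Reactants: 6 (7S)-7-hydroxylongipin-2-en-1-one
Product: 8 (6S,7S)-7-O,14-C-(diethylsilanediyl)-7-hydroxylongipin-2-en-1-one (trans-fused oxasilolane), via diethyl(hydrido)silyl ether 7 (not isolated)
Conditions: Et2SiHCl, Et3N, DMAP (cat.), CH2Cl2, 0 °C → rt, filter and evaporate; then [Ir(cod)(OMe)]2 (2 mol %), 3,4,7,8-tetramethyl-1,10-phenanthroline (5 mol %), norbornene, THF, 100 °C (sealed vessel)
Reagents that add atoms: chlorodiethylsilane, CC[SiH](Cl)CC
Why: Silyl ether formation with the chlorosilane (no metal hydride, so the enone is untouched) is followed by hydroxyl-directed iridium-catalysed dehydrogenative silylation of a γ primary C–H bond (Si–H oxidative addition, methyl C–H activation, C–Si reductive elimination, norbornene as hydrogen acceptor); only the two C6 methyls can give a five-membered oxasilolane, and C14 is expected to react because the 7-siloxy group sits pseudo-equatorial on the twisted four-carbon bridge, where C14 is the equatorial-like methyl gauche to oxygen and anti to C8, the arrangement that gives the trans-fused ring in 3-hydroxy-4,4-dimethyl terpenoids, so the C6 stereocentre is set by substrate control.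

Step 7
Reactants: 8 (6S,7S)-7-O,14-C-(diethylsilanediyl)-7-hydroxylongipin-2-en-1-one
Product: 9 (6R,7S)-7,14-dihydroxylongipin-2-en-1-one
Conditions: H2O2 (30% aq.), KHCO3, THF/MeOH (1:1), rt → 40 °C
Reagents that add atoms: hydrogen peroxide, OO
Why: Tamao–Fleming oxidation, in which hydroperoxide adds to the alkoxysilane, C14 migrates from silicon to oxygen with retention and the Si–O bonds hydrolyse to the 1,3-diol; under bicarbonate buffering the hindered β,β-disubstituted enone should escape Weitz–Scheffer epoxidation, and no stereocentre is touched.

Step 8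
Reactants: 9 (6R,7S)-7,14-dihydroxylongipin-2-en-1-one; 10 angelic acid
Product: 13 7,14-di-O-angeloyl-7,14-dihydroxylongipin-2-en-1-one (target), via angelic 2,4,6-trichlorobenzoic anhydride 11 (not isolated), via 14-monoangelate 12 (not isolated)
Conditions: 10 (excess), 2,4,6-Cl3C6H2COCl, Et3N, toluene, rt, 2 h; then 9, toluene, 80 °C
Reagents that add atoms: angelic acid (10), C/C=C(/C)C(O)=O
Why: Yamaguchi-type mixed-anhydride esterification, in which the alcohols attack the angeloyl carbonyl of 11 because the trichlorobenzoyl carbonyl is shielded by its two ortho chlorines, the primary C14 hydroxyl first and the neopentylic C7 hydroxyl on heating; leaving out a nucleophilic catalyst avoids the conjugate addition–elimination that would turn the Z-angelate into the E-tiglate, and no stereocentre is touched.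

Compound list
1 | (2E,6E)-farnesol, (2E,6E)-3,7,11-trimethyldodeca-2,6,10-trien-1-ol | CC(C)=CCC/C(C)=C/CC/C(C)=C/CO | starting material
2 | (2E,6E)-farnesyl chloride, (2E,6E)-1-chloro-3,7,11-trimethyldodeca-2,6,10-triene | CC(C)=CCC/C(C)=C/CC/C(C)=C/CCl | intermediate
3 | (2E,6E)-farnesyl diphosphate (trisammonium salt, drawn as free acid) | CC(C)=CCC/C(C)=C/CC/C(C)=C/COP(O)(=O)OP(O)(O)=O | intermediate
4 | (+)-α-longipinene, (4R,5R,10S,11R)-longipin-2-ene; (1R,2S,7R,8R)-2,6,6,9-tetramethyltricyclo[5.4.0.0(2,8)]undec-9-ene | CC1(C)[C@@H]2[C@H]3CC=C(C)[C@@H]2[C@@]3(C)CCC1 | intermediate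
5 | (4R,5S,10R,11R)-longipin-2-en-1-one | CC1(C)[C@@H]2[C@H]3C(=O)C=C(C)[C@@H]2[C@@]3(C)CCC1 | intermediate
6 | (4R,5S,7S,10R,11R)-7-hydroxylongipin-2-en-1-one (OH on the face turned toward C11) | CC1(C)[C@@H]2[C@H]3C(=O)C=C(C)[C@@H]2[C@@]3(C)CC[C@@H]1O | intermediate
7 | 7-O-diethyl(hydrido)silyl ether of 6 | CC1(C)[C@@H]2[C@H]3C(=O)C=C(C)[C@@H]2[C@@]3(C)CC[C@@H]1O[SiH](CC)CC | intermediate
8 | (6S,7S)-7-O,14-C-(diethylsilanediyl)-7-hydroxylongipin-2-en-1-one: 2,2-diethyl-1-oxa-2-silacyclopentane trans-fused at C6–C7, oxygen on C7, silicon on C14 | CC[Si]4(CC)C[C@@]1(C)[C@@H]2[C@H]3C(=O)C=C(C)[C@@H]2[C@@]3(C)CC[C@@H]1O4 | intermediate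
9 | (4R,5S,6R,7S,10R,11R)-7,14-dihydroxylongipin-2-en-1-one (C14–OH trans to C7–OH) | OC[C@@]1(C)[C@@H]2[C@H]3C(=O)C=C(C)[C@@H]2[C@@]3(C)CC[C@@H]1O | intermediate
10 | angelic acid, (Z)-2-methylbut-2-enoic acid | C/C=C(/C)C(O)=O | starting material
11 | angelic 2,4,6-trichlorobenzoic anhydride | C/C=C(/C)C(=O)OC(=O)c1c(Cl)cc(Cl)cc1Cl | intermediate
12 | (6R,7S)-14-angeloyloxy-7-hydroxylongipin-2-en-1-one | C/C=C(/C)C(=O)OC[C@@]1(C)[C@@H]2[C@H]3C(=O)C=C(C)[C@@H]2[C@@]3(C)CC[C@@H]1O | intermediate
13 | CNP0240716.1, (4R,5S,6R,7S,10R,11R)-7,14-bis[(Z)-2-methylbut-2-enoyloxy]longipin-2-en-1-one | C/C=C(/C)C(=O)OC[C@@]1(C)[C@@H]2[C@H]3C(=O)C=C(C)[C@@H]2[C@@]3(C)CC[C@@H]1OC(=O)/C(C)=C\C | target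

Total step count: 8. Longest linear sequence: 8 steps (1 to 13); angelic acid 10 enters in the last step.

Steps most likely to fail

Step 5. What may go wrong: oxygen insertion at C8 or C9 instead of C7, delivery of oxygen to the wrong face of C7, or over-oxidation of the new alcohol. The fallback sets the C7 stereocentre by carbonyl reduction instead of by C–H insertion; it still needs an enzyme that finds C7, but no longer one that finds the right face. It sets out from 5: a hydroxylase variant is accepted on C7 site selectivity alone, whichever face it serves, which would give (7R)-7-hydroxylongipin-2-en-1-one F1, alone or mixed with 6. The crude alcohols would be oxidised with Dess–Martin periodinane (CH2Cl2, NaHCO3, rt) to longipin-2-ene-1,7-dione F2. The saturated C7 ketone would then be reduced by a ketoreductase (NADP+, isopropanol, buffer pH 7, 30 °C) chosen from a panel for hydride delivery to the face turned toward C4, leaving the conjugated C1 ketone alone. The route is rejoined at 6.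

Step 6. What may go wrong: C–H activation at the cis methyl C15 or at both methyls, and reduction of the enone by iridium hydride or hydrosilane. The fallback is oxime-directed, palladium-catalysed methyl acetoxylation from the C7 ketone, which uses no silane and a different selectivity-determining geometry. It sets out from 6: Dess–Martin oxidation would give the dione F2, and NH2OH·HCl/NaOAc (EtOH, 60 °C) the (7E)-longipin-2-ene-1,7-dione dioxime F3, whose C7 oxime hydroxyl lies anti to quaternary C6 so that nitrogen points at the C6 methyls. Pd(OAc)2 (5 mol %) and PhI(OAc)2 in AcOH/Ac2O at 80–100 °C should acetylate both oximes in the flask and acetoxylate the methyl lying in the C=N plane through a five-membered palladacycle, giving 14-acetoxylongipin-2-ene-1,7-dione bis(O-acetyloxime) F4. NaHSO3 in aqueous ethanol (80 °C) would cleave both oximes to 14-acetoxylongipin-2-ene-1,7-dione F5. Ketoreductase reduction of the C7 ketone, as in the fallback for step 5, would give (7S)-14-acetoxy-7-hydroxylongipin-2-en-1-one F6, and K2CO3/MeOH would remove the acetate. The route is rejoined at 9.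

Step 8. What may go wrong: incomplete acylation of the neopentylic C7 hydroxyl, and Z-to-E isomerisation of the angelate under the forcing conditions needed. The fallback builds the Z alkene after the acylation. It sets out from 9: DCC/DMAP esterification of both hydroxyls with 2-[bis(2,2,2-trifluoroethoxy)phosphoryl]propanoic acid (from saponification of its methyl ester) would give 7,14-bis{2-[bis(2,2,2-trifluoroethoxy)phosphoryl]propanoyloxy}longipin-2-en-1-one F7. Still–Gennari olefination (KN(SiMe3)2, 18-crown-6, THF, −78 °C, then acetaldehyde) should then form both (Z)-2-methylbut-2-enoates directly, because the phosphonate α-hydrogens are far more acidic than the γ-hydrogens of the enone. The route is rejoined at 13.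

Further compounds
F1 | step 5 | (7R)-7-hydroxylongipin-2-en-1-one | CC1(C)[C@@H]2[C@H]3C(=O)C=C(C)[C@@H]2[C@@]3(C)CC[C@H]1O
F2 | step 5 | longipin-2-ene-1,7-dione | CC1(C)[C@@H]2[C@H]3C(=O)C=C(C)[C@@H]2[C@@]3(C)CCC1=O
F3 | step 6 | (7E)-longipin-2-ene-1,7-dione dioxime (C1 oxime geometry as formed) | CC1(C)[C@@H]2[C@H]3C(=NO)C=C(C)[C@@H]2[C@@]3(C)CC\C1=N/O
F4 | step 6 | 14-acetoxylongipin-2-ene-1,7-dione bis(O-acetyloxime) | CC(=O)OC[C@@]1(C)[C@@H]2[C@H]3C(=NOC(C)=O)C=C(C)[C@@H]2[C@@]3(C)CC\C1=N/OC(C)=O
F5 | step 6 | 14-acetoxylongipin-2-ene-1,7-dione | CC(=O)OC[C@@]1(C)[C@@H]2[C@H]3C(=O)C=C(C)[C@@H]2[C@@]3(C)CCC1=O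
F6 | step 6 | (7S)-14-acetoxy-7-hydroxylongipin-2-en-1-one | CC(=O)OC[C@@]1(C)[C@@H]2[C@H]3C(=O)C=C(C)[C@@H]2[C@@]3(C)CC[C@@H]1O
F7 | step 8 | 7,14-bis{2-[bis(2,2,2-trifluoroethoxy)phosphoryl]propanoyloxy}longipin-2-en-1-one (mixture of epimers at the two phosphonate α-carbons) | CC(P(=O)(OCC(F)(F)F)OCC(F)(F)F)C(=O)OC[C@@]1(C)[C@@H]2[C@H]3C(=O)C=C(C)[C@@H]2[C@@]3(C)CC[C@@H]1OC(=O)C(C)P(=O)(OCC(F)(F)F)OCC(F)(F)F
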